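A share read from the winter run at equal hours carries the winter charge of reagent with it, and neither asked flask has that charge.

common to all: substrate 0.19 M

| charge | reagent | temperature | remark | time |
|---|---|---|---|---|
| autumn | 0.57 equiv | 45 °C | run made earlier |  |
| winter | 1.4 equiv | 60 °C | run made earlier |  |
| Sunday's | 0.900 equiv | 60 °C |  | 8.0 h |
| Tuesday's | 1.80 equiv | 60 °C |  | 2.0 h |

- autumn (time / h: bis adduct / %, triple product / %, isomer of the product / %): 0.833: 5, 0, 2; 1.33: 2, 0, 0; 3.00: 3, 0, 0; 4.00: 1, 2, 1; 6.00: 3, 3, 0; 12.0: 5, 4, 3
- winter (time / h: bis adduct / %, triple product / %, isomer of the product / %): 0.417: 7, 0, 0; 0.667: 6, 1, 0; 1.33: 9, 3, 3; 2.00: 11, 10, 8; 3.00: 9, 14, 8; 6.00: 11, 19, 15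

(standard deviation of a reading: 1.5 percentage points)

- the flask that ends with the higher share of bis adduct in all that became bis adduct or triple product or isomer of the product, or "neither" when 2 percentage points or less lies between them (Sunday's / Tuesday's / neither)
- share of bis adduct in all that became bis adduct or triple product or isomer of the product, Sunday's
- share of bis adduct in all that became bis adduct or triple product or isomer of the product, Tuesday's

Minutes of the meeting on Sunday's and Tuesday's flasks. The analyst reported that in the winter run the bis adduct reads 11%, 9% and 11% from 2.00 h to 6.00 h, flat within the scatter of 1.5 percentage points. She proposed freezing c(bis adduct) at the mean of these readings, 10.3%, which is the steady-state approximation. She defined the follow-on ratio R as c(triple product) plus c(isomer of the product), over c(bis adduct), so that the asked share is one over one plus R. With that frozen value, the winter readings give R = 1.74 at 2.00 h and 3.29 at 6.00 h, and the winter climb of R, read from these scattered readings, is κ = 0.387 h⁻¹.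

The process chemist argued that more reagent should turn a flask faster, and moved to count each flask's hours in winter hours: its time multiplied by its equivalents over the winter equivalents. This is an assumption, and no run has tested it. It gives 5.14 h for Sunday's and 2.57 h for Tuesday's.

My own reckoning as secretary, along that line, gives 25.3% for Sunday's and 33.7% for Tuesday's. The forecast stood higher on both , at 29% for Sunday's and 36% for Tuesday's, the latter on the ground that “Extra reagent speeds both bis formation and its follow-on reactions”, and it chose Tuesday's.

Sunday's ends at 23.6% and Tuesday's at 31.3%, so Tuesday's is higher. Sunday's still holds 2.7% of its reagent at 8.00 h. Sunday's end ratio R is 3.24, which at κ = 0.387 h⁻¹ corresponds to 5.88 h in winter hours, against the 5.14 h reckoned.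

    substrate + reagent → single product + released group (k = 0.0355 L mol⁻¹ min⁻¹, Ea = 82.0 kJ mol⁻¹)
    reagent + single product → bis adduct + released group (k = 0.0566 L mol⁻¹ min⁻¹, Ea = 60.0 kJ mol⁻¹)
    reagent + bis adduct → triple product + released group (k = 0.0904 L mol⁻¹ min⁻¹, Ea = 62.0 kJ mol⁻¹)
    bis adduct ⇌ isomer of the product (K = 2.10, k = 0.0126 min⁻¹, Ea = 105 kJ mol⁻¹, ΔH = 4.00 kJ mol⁻¹)
    (constants at 60 °C)

Sunday's flask read at 2.0 h counts 1.29 h in winter hours, less than the 2.00 h at which the span of κ begins, and κ carried back there gives a share of 40.6%. The computed share is 44.4%.

The earlier runs and the new flask were generated by integration with made-up constants.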